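**Retrosynthetic overview**

1. Ring A (the free pyrrol-2-yl group on the C=N carbon of ring B) is attached last, by Suzuki–Miyaura coupling to the imidoyl triflate of the ring B lactam.
2. The strategy rests on the chain of seven unfunctionalised CH2 groups that joins C-5 of pyrrole ring C to the chain-bearing CH of tetrahydropyran ring D; the 12-membered ansa ring is therefore opened at the C4–C5 bond of this chain (ring-closing metathesis, then H2), away from all four stereocentres.
3. The metathesis substrate is the finished spiro N,O-ketal (rings B and D) carrying a pent-4-enyl arm on the ring D methine and a but-3-enyl arm on ring C; rings B and D come from a 2-substituted 3-methoxyfuran by singlet-oxygen oxidation, ammonia and acid-mediated spiroketalisation (spiro centre under thermodynamic control).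
4. The furyl–pyrrolyl methine is made by Friedel–Crafts alkylation of 2-(but-3-enyl)pyrrole with a 3-methoxyfurfuryl alcohol, which comes from 2-lithio-3-methoxyfuran and the trans lactone obtained by alkylating (S)-γ-valerolactone with 5-iodopent-1-ene.
5. Order of ring formation: ring C (bought, as pyrrole-2-carboxaldehyde), ring B (furan to hydroxy lactam), ring D (spiro closure), the 12-membered ansa ring (metathesis), ring A (coupling).

Key step: step 13

Assumption: 5-iodopent-1-ene is taken as a purchased reagent (otherwise it is one NaI/acetone exchange from 5-bromopent-1-ene).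

**Route**

Step 1
Reactants: 1 (S)-γ-valerolactone; 2 5-iodopent-1-ene
Product: 3 (3S,5S)-5-methyl-3-(pent-4-en-1-yl)oxolan-2-one
Conditions: LiN(i-Pr)2, THF, −78 °C; then 2, DMPU, −78 → −30 °C
Reagents that add atoms: none
Why: SN2 alkylation of the lithium enolate of a γ-substituted butyrolactone with a primary iodide should take place on the enolate face anti to the C-5 methyl group, which sets C-3 as (S), trans to C-5, the minor cis isomer being removed by chromatography.

Step 2
Reactants: 4 3-bromofuran
Product: 5 3-methoxyfuran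
Conditions: NaOMe, CuBr (10 mol %), MeOH–NMP, 100 °C, sealed tube
Reagents that add atoms: sodium methoxide, C[O-].[Na+]
Why: Ullmann-type copper-catalysed methoxylation of a heteroaryl bromide replaces bromide by methoxide at C-3 and leaves the furan ring intact.

Step 3
Reactants: 5 3-methoxyfuran; 3 (3S,5S)-5-methyl-3-(pent-4-en-1-yl)oxolan-2-one
Product: 7 (2S,4S)-4-hydroxy-1-(3-methoxyfuran-2-yl)-2-(pent-4-en-1-yl)pentan-1-one, via 2-lithio-3-methoxyfuran 6 (not isolated)
Conditions: 5, n-BuLi, THF, −78 → 0 °C; then 3, −78 °C; AcOH quench at −78 °C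
Reagents that add atoms: none
Why: Directed lithiation of 3-methoxyfuran at C-2 (between the ring oxygen and OMe) followed by addition of the aryllithium to the lactone carbonyl (acyl substitution that stops at the ketone because the lithium hemiketalate persists at −78 °C) opens the lactone to the γ-hydroxy ketone, and the cold acidic quench avoids enolisation of the α-stereocentre.

Step 4
Reactants: 7 (2S,4S)-4-hydroxy-1-(3-methoxyfuran-2-yl)-2-(pent-4-en-1-yl)pentan-1-one
Product: 8 (2S,4S)-4-(tert-butyldimethylsilyloxy)-1-(3-methoxyfuran-2-yl)-2-(pent-4-en-1-yl)pentan-1-one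
Conditions: TBSCl, imidazole, DMF, 0 °C → rt
Reagents that add atoms: tert-butyldimethylsilyl chloride, CC(C)(C)[Si](C)(C)Cl
Why: O-Silylation (silyl ether formation) of the secondary alcohol prevents its cyclisation onto the later carbocation and makes this arm the bulkier one for the facial control in step 8.

Step 5
Reactants: 8 (2S,4S)-4-(tert-butyldimethylsilyloxy)-1-(3-methoxyfuran-2-yl)-2-(pent-4-en-1-yl)pentan-1-one
Product: 9 (2S,4S)-4-(tert-butyldimethylsilyloxy)-1-(3-methoxyfuran-2-yl)-2-(pent-4-en-1-yl)pentan-1-ol (both C-1 epimers)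
Conditions: NaBH4, MeOH, 0 °C → rt
Reagents that add atoms: none
Why: Borohydride reduction of the aryl ketone gives the furfuryl alcohol as a mixture of carbinol epimers, which is of no consequence because this carbon is ionised in step 8.

Step 6
Reactants: 10 pyrrole-2-carboxaldehyde; 11 allylmagnesium bromide
Product: 12 1-(1H-pyrrol-2-yl)but-3-en-1-ol (racemic)
Conditions: 11 (2.2 equiv), THF, −78 → 0 °C; H2O quench
Reagents that add atoms: none
Why: Grignard addition to the aldehyde, after deprotonation of N–H by the first equivalent, gives the pyrrolyl carbinol, whose stereocentre is removed in step 7.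

Step 7
Reactants: 12 1-(1H-pyrrol-2-yl)but-3-en-1-ol
Product: 13 2-(but-3-en-1-yl)-1H-pyrrole
Conditions: LiAlH4, THF, reflux; H2O/NaOH work-up
Reagents that add atoms: none
Why: Hydride deoxygenation of a pyrrol-2-yl carbinol: the N-metallated alkoxide eliminates to the azafulvene, which takes up hydride at the exocyclic carbon, while the isolated terminal alkene is inert to LiAlH4.

Step 8
Reactants: 9 (2S,4S)-4-(tert-butyldimethylsilyloxy)-1-(3-methoxyfuran-2-yl)-2-(pent-4-en-1-yl)pentan-1-ol; 13 2-(but-3-en-1-yl)-1H-pyrrole
Product: 14 2-(but-3-en-1-yl)-5-[(1S,2S,4S)-4-(tert-butyldimethylsilyloxy)-1-(3-methoxyfuran-2-yl)-2-(pent-4-en-1-yl)pentyl]-1H-pyrrole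
Conditions: 13 (3 equiv), BF3·OEt2 (20 mol %), 4 Å MS, CH2Cl2, −78 → −40 °C
Reagents that add atoms: none
Why: Friedel–Crafts (SN1) alkylation of the free α-position of the pyrrole by the 3-methoxyfurfuryl cation released from 9; with the C-2 hydrogen eclipsing the cation plane to minimise allylic strain, the pyrrole should enter anti to the β-branched silyloxypropyl arm (the same face results if the silyl ether oxygen first bridges the cation and is displaced with inversion), which sets C-1 as (S), any epimer being removed by chromatography.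

Step 9
Reactants: 14 2-(but-3-en-1-yl)-5-[(1S,2S,4S)-4-(tert-butyldimethylsilyloxy)-1-(3-methoxyfuran-2-yl)-2-(pent-4-en-1-yl)pentyl]-1H-pyrrole
Product: 15 tert-butyl 2-(but-3-en-1-yl)-5-[(1S,2S,4S)-4-(tert-butyldimethylsilyloxy)-1-(3-methoxyfuran-2-yl)-2-(pent-4-en-1-yl)pentyl]-1H-pyrrole-1-carboxylate
Conditions: Boc2O, DMAP (cat.), MeCN, rt
Reagents that add atoms: di-tert-butyl dicarbonate, CC(C)(C)OC(=O)OC(=O)OC(C)(C)C
Why: N-Acylation of the pyrrole (carbamate formation) withdraws electron density from ring C so that singlet oxygen in step 10 attacks only the methoxyfuran.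

Step 10
Reactants: 15 tert-butyl 2-(but-3-en-1-yl)-5-[(1S,2S,4S)-4-(tert-butyldimethylsilyloxy)-1-(3-methoxyfuran-2-yl)-2-(pent-4-en-1-yl)pentyl]-1H-pyrrole-1-carboxylate
Product: 18 tert-butyl 2-(but-3-en-1-yl)-5-[(1S,2S,4S)-4-(tert-butyldimethylsilyloxy)-1-(2-hydroxy-3-methoxy-5-oxo-2,5-dihydro-1H-pyrrol-2-yl)-2-(pent-4-en-1-yl)pentyl]-1H-pyrrole-1-carboxylate (hydroxy lactam), via furan endoperoxide 16 (not isolated), via γ-hydroxybutenolide 17 (not isolated)
Conditions: O2, hν (visible), tetraphenylporphyrin (cat.), CH2Cl2, −78 °C; then i-Pr2NEt, −78 → 0 °C; then NH3 (7 M in MeOH), rt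
Reagents that add atoms: dioxygen, O=O; ammonia, N
Why: [4+2] Cycloaddition of singlet oxygen to the electron-rich 3-methoxyfuran (much faster than to the N-Boc pyrrole or the monosubstituted alkenes), Kornblum–DeLaMare fragmentation of the endoperoxide at the C-5 hydrogen to the γ-hydroxybutenolide and ammonolysis of this pseudo-acid with reclosure on nitrogen give the 5-hydroxy lactam, whose hemiaminal carbon stays configurationally mobile while the three set stereocentres are not touched.

Step 11
Reactants: 18 hydroxy lactam silyl ether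
Product: 20 tert-butyl 2-(but-3-en-1-yl)-5-[(5R,7S,9S,10S)-4-methoxy-7-methyl-2-oxo-9-(pent-4-en-1-yl)-6-oxa-1-azaspiro[4.5]dec-3-en-10-yl]-1H-pyrrole-1-carboxylate, via desilylated hydroxy lactam 19 (not isolated)
Conditions: CSA (0.3 equiv), MeOH–CH2Cl2 (1:4), 0 °C → rt; Et3N quench
Reagents that add atoms: none
Why: Acid-catalysed methanolysis of the silyl ether, ionisation of the hemiaminal to the N-acyliminium ion and its capture by the freed hydroxyl (6-exo-trig spiro N,O-ketalisation) run under thermodynamic control, which should place nitrogen axial on ring D (anomeric effect) with the pentenyl and pyrrolyl groups equatorial at the cost of an axial methyl group and so give the (5R) spiro centre, the epimer being re-equilibrated under the same conditions.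

Step 12
Reactants: 20 N-Boc spiro lactam
Product: 21 (5R,7S,9S,10S)-10-[5-(but-3-en-1-yl)-1H-pyrrol-2-yl]-4-methoxy-7-methyl-9-(pent-4-en-1-yl)-6-oxa-1-azaspiro[4.5]dec-3-en-2-one
Conditions: K2CO3, MeOH, 40 °C
Reagents that add atoms: none
Why: Base-catalysed methanolysis (transacylation) of the N-acyl pyrrole frees the N–H that has to point into the ansa ring, while the lactam, the enol ether and the N,O-ketal are stable to carbonate in methanol.

Step 13
Reactants: 21 spiro lactam diene
Product: 22 unsaturated ansa spiro lactam (E and Z), the two arms of 21 joined as a (CH2)3–CH=CH–(CH2)2 chain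
Conditions: second-generation Grubbs catalyst RuCl2(=CHPh)(H2IMes)(PCy3) (10 mol %), 1,4-benzoquinone (20 mol %), CH2Cl2 (1 mM), reflux
Reagents that add atoms: none
Why: Ring-closing olefin metathesis: the ruthenium benzylidene exchanges onto one terminal alkene, the new alkylidene adds to the other alkene in a [2+2] step and the ruthenacyclobutane collapses with loss of ethene, which makes the closure irreversible in an open refluxing system. The closest known reaction type is the metathesis macrocyclisation of α,ω-dienes to 12-membered carbocycles and pyrrolophanes with this catalyst. The 12-membered ansa ring (counted through N-1 of ring C) is closed in the endo mode by forming the C4=C5 bond of the chain, three CH2 from C-9 and two CH2 from the pyrrole, so that no strain is built in next to a stereocentre. No stereocentre is formed and the alkene geometry is irrelevant because step 14 saturates it. The selectivity needed is ring closure over oligomerisation, and it is secured by high dilution and by the chair of ring D, which holds the groups on C-9 and C-10 both equatorial and therefore gauche, with the pyrrole N–H pointing into the forming ring. Ring B is carried as the neutral lactam so that no basic nitrogen is offered to ruthenium, its trisubstituted carbonyl-conjugated enol ether alkene is too hindered to enter the cycle, and benzoquinone suppresses alkene migration.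

Step 14
Reactants: 22 unsaturated ansa spiro lactam
Product: 23 saturated macrocyclic spiro lactam (heptamethylene ansa chain)
Conditions: H2 (1 atm), 10% Pd/C, EtOAc, rt
Reagents that add atoms: none
Why: Heterogeneous catalytic hydrogenation saturates the disubstituted ring alkene (both geometrical isomers converge) while the pyrrole and the trisubstituted, carbonyl-conjugated enol ether alkene of ring B are not reduced under these mild conditions.

Step 15
Reactants: 23 saturated macrocyclic spiro lactam
Product: 24 imidoyl triflate of 23 (2-triflyloxy-2H-pyrrole form of ring B)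
Conditions: Tf2O, 2,6-di-tert-butyl-4-methylpyridine, CH2Cl2, −78 → 0 °C
Reagents that add atoms: trifluoromethanesulfonic anhydride, O=S(=O)(OS(=O)(=O)C(F)(F)F)C(F)(F)F
Why: O-Sulfonylation of the secondary lactam (imidoyl triflate formation) at the nucleophilic vinylogous-carbamate oxygen creates the C=N bond of ring B and a leaving group for cross-coupling, the hindered base protecting the acid-labile N,O-ketal and the pyrrole.

Step 16
Reactants: 24 imidoyl triflate; 25 [1-(tert-butoxycarbonyl)-1H-pyrrol-2-yl]boronic acid
Product: 27 premarineosin A, via N-Boc-premarineosin A 26 (not isolated)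
Conditions: Pd(PPh3)4 (10 mol %), Na2CO3 (2 M aq), DME, 80 °C; then NaOMe, MeOH, rt
Reagents that add atoms: none
Why: Suzuki–Miyaura coupling of the imidoyl triflate with the 2-pyrrolylboronic acid attaches ring A at the C=N carbon, and methoxide then cleaves the N-Boc group of ring A by transacylation without affecting any stereocentre.

**Compound list**

1 | (S)-γ-valerolactone, (5S)-5-methyloxolan-2-one | C[C@H]1CCC(=O)O1 | starting material
2 | 5-iodopent-1-ene | C=CCCCI | starting material
3 | (3S,5S)-5-methyl-3-(pent-4-en-1-yl)oxolan-2-one (trans lactone) | C[C@H]1C[C@H](CCCC=C)C(=O)O1 | intermediate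
4 | 3-bromofuran | Brc1ccoc1 | starting material
5 | 3-methoxyfuran | COc1ccoc1 | intermediate
6 | 2-lithio-3-methoxyfuran | COc1ccoc1[Li] | intermediate
7 | (2S,4S)-4-hydroxy-1-(3-methoxyfuran-2-yl)-2-(pent-4-en-1-yl)pentan-1-one | C[C@H](O)C[C@H](CCCC=C)C(=O)c1occc1OC | intermediate
8 | (2S,4S)-4-(tert-butyldimethylsilyloxy)-1-(3-methoxyfuran-2-yl)-2-(pent-4-en-1-yl)pentan-1-one | C[C@H](O[Si](C)(C)C(C)(C)C)C[C@H](CCCC=C)C(=O)c1occc1OC | intermediate
9 | (2S,4S)-4-(tert-butyldimethylsilyloxy)-1-(3-methoxyfuran-2-yl)-2-(pent-4-en-1-yl)pentan-1-ol, both C-1 epimers | C[C@H](O[Si](C)(C)C(C)(C)C)C[C@H](CCCC=C)C(O)c1occc1OC | intermediate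
10 | pyrrole-2-carboxaldehyde | O=Cc1ccc[nH]1 | starting material
11 | allylmagnesium bromide | C=CC[Mg]Br | starting material
12 | 1-(1H-pyrrol-2-yl)but-3-en-1-ol, racemic | OC(CC=C)c1ccc[nH]1 | intermediate
13 | 2-(but-3-en-1-yl)-1H-pyrrole | C=CCCc1ccc[nH]1 | intermediate
14 | 2-(but-3-en-1-yl)-5-[(1S,2S,4S)-4-(tert-butyldimethylsilyloxy)-1-(3-methoxyfuran-2-yl)-2-(pent-4-en-1-yl)pentyl]-1H-pyrrole | C[C@H](O[Si](C)(C)C(C)(C)C)C[C@H](CCCC=C)[C@H](c1occc1OC)c1ccc(CCC=C)[nH]1 | intermediate
15 | tert-butyl 2-(but-3-en-1-yl)-5-[(1S,2S,4S)-4-(tert-butyldimethylsilyloxy)-1-(3-methoxyfuran-2-yl)-2-(pent-4-en-1-yl)pentyl]-1H-pyrrole-1-carboxylate | C[C@H](O[Si](C)(C)C(C)(C)C)C[C@H](CCCC=C)[C@H](c1occc1OC)c1ccc(CCC=C)n1C(=O)OC(C)(C)C | intermediate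
16 | furan endoperoxide of 15: the furyl group replaced by 6-methoxy-2,3,7-trioxabicyclo[2.2.1]hept-5-en-1-yl, bicycle as a mixture of faces | C[C@H](O[Si](C)(C)C(C)(C)C)C[C@H](CCCC=C)[C@H](C12OOC(C=C1OC)O2)c1ccc(CCC=C)n1C(=O)OC(C)(C)C | intermediate
17 | γ-hydroxybutenolide: the furyl group of 15 replaced by 2-hydroxy-3-methoxy-5-oxo-2,5-dihydrofuran-2-yl, hemiketal carbon as a mixture | C[C@H](O[Si](C)(C)C(C)(C)C)C[C@H](CCCC=C)[C@H](C1(O)OC(=O)C=C1OC)c1ccc(CCC=C)n1C(=O)OC(C)(C)C | intermediate
18 | hydroxy lactam: tert-butyl 2-(but-3-en-1-yl)-5-[(1S,2S,4S)-4-(tert-butyldimethylsilyloxy)-1-(2-hydroxy-3-methoxy-5-oxo-2,5-dihydro-1H-pyrrol-2-yl)-2-(pent-4-en-1-yl)pentyl]-1H-pyrrole-1-carboxylate, hemiaminal carbon as a mixture | C[C@H](O[Si](C)(C)C(C)(C)C)C[C@H](CCCC=C)[C@H](C1(O)NC(=O)C=C1OC)c1ccc(CCC=C)n1C(=O)OC(C)(C)C | intermediate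
19 | desilylated hydroxy lactam: 18 with a free (4S) secondary alcohol | C[C@H](O)C[C@H](CCCC=C)[C@H](C1(O)NC(=O)C=C1OC)c1ccc(CCC=C)n1C(=O)OC(C)(C)C | intermediate
20 | tert-butyl 2-(but-3-en-1-yl)-5-[(5R,7S,9S,10S)-4-methoxy-7-methyl-2-oxo-9-(pent-4-en-1-yl)-6-oxa-1-azaspiro[4.5]dec-3-en-10-yl]-1H-pyrrole-1-carboxylate | COC1=CC(=O)N[C@]12O[C@@H](C)C[C@H](CCCC=C)[C@H]2c2ccc(CCC=C)n2C(=O)OC(C)(C)C | intermediate
21 | (5R,7S,9S,10S)-10-[5-(but-3-en-1-yl)-1H-pyrrol-2-yl]-4-methoxy-7-methyl-9-(pent-4-en-1-yl)-6-oxa-1-azaspiro[4.5]dec-3-en-2-one (metathesis precursor) | COC1=CC(=O)N[C@]12O[C@@H](C)C[C@H](CCCC=C)[C@H]2c2ccc(CCC=C)[nH]2 | intermediate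
22 | unsaturated ansa spiro lactam, E and Z: 12-membered ring closed through a (CH2)3–CH=CH–(CH2)2 chain between C-9 and C-5 of the pyrrole, stereocentres as in 21 | COC1=CC(=O)N[C@]12O[C@@H](C)C[C@@H]1CCCC=CCCc3ccc([nH]3)[C@H]12 | intermediate
23 | saturated macrocyclic spiro lactam: heptamethylene ansa chain, stereocentres as in 21 | COC1=CC(=O)N[C@]12O[C@@H](C)C[C@@H]1CCCCCCCc3ccc([nH]3)[C@H]12 | intermediate
24 | imidoyl triflate of 23: ring B as 3-methoxy-5-(trifluoromethanesulfonyloxy)-2H-pyrrole | COC1=CC(OS(=O)(=O)C(F)(F)F)=N[C@]12O[C@@H](C)C[C@@H]1CCCCCCCc3ccc([nH]3)[C@H]12 | intermediate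
25 | [1-(tert-butoxycarbonyl)-1H-pyrrol-2-yl]boronic acid | CC(C)(C)OC(=O)n1cccc1B(O)O | starting material
26 | N-Boc-premarineosin A: Boc on the nitrogen of ring A | COC1=CC(c2cccn2C(=O)OC(C)(C)C)=N[C@]12O[C@@H](C)C[C@@H]1CCCCCCCc3ccc([nH]3)[C@H]12 | intermediate
27 | premarineosin A | COC1=CC(c2ccc[nH]2)=N[C@]12O[C@@H](C)C[C@@H]1CCCCCCCc3ccc([nH]3)[C@H]12 | target

**Step count and risks**

Total step count: 16.
Longest linear sequence: 13 steps (steps 1, 3, 4, 5, 8, 9, 10, 11, 12, 13, 14, 15, 16, from (S)-γ-valerolactone; the branch from 3-bromofuran is equally long).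

Steps most likely to fail:

Step 8 (Friedel–Crafts alkylation). The capture of the furfuryl cation may show poor facial discrimination, because the two arms on the neighbouring carbon differ only beyond their first CH2. The cation may also lose a proton to an alkenylfuran, whose re-protonation would scramble the adjacent centre. The fallback sets out from 3 and returns at 14; it exchanges the roles of the two heteroarenes and places the new centre under catalyst control. Lactone 3 is reduced with i-Bu2AlH (CH2Cl2, −78 °C) to the lactol F1. The magnesium derivative of pyrrole 13 (EtMgBr, THF) adds through its free α-carbon to the open hydroxy aldehyde form and gives the pyrrol-2-yl carbinol diol F2. A chiral BINOL-derived phosphoric acid (TRIP, the enantiomer matched with the resident centre, found by trying both; 10 mol %, toluene, −40 °C) ionises F2 to a hydrogen-bonded azafulvene–phosphate pair. This pair alkylates 3-methoxyfuran 5 at C-2 (asymmetric Friedel–Crafts alkylation under chiral Brønsted acid catalysis) to give the hydroxy diarylmethane F3. Silylation (TBSCl, imidazole, DMF) then returns to 14.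

Step 11 (spiro N,O-ketalisation). With both arms still free, equilibration may prefer the spiro epimer in which the two arms stand axial and the methyl group equatorial. On long exposure the N-acyliminium ion may also lose the adjacent methine proton to a 5-ylidene lactam and so erode the pyrrolyl-bearing centre. The fallback sets out from 18 and returns at 22. The acid treatment is kept short and the spiro-epimeric N-Boc lactam F4 is carried on instead of being recycled. K2CO3 in MeOH gives the spiro-epimeric diene F5. F5 is cyclised with the second-generation Grubbs catalyst RuCl2(=CHPh)(H2IMes)(PCy3) in toluene at 80 °C in the presence of CSA (10 mol %), so that spiro equilibration and ring closure run together. Once the ansa bridge exists it ties both arms equatorial, the diaxial alternative is no longer available, and the anomerically favoured epimer 22 becomes the resting point. The spiro centre is then fixed by the macrocycle and not by the free bicycle.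

Step 13 (ring-closing metathesis). Intermolecular metathesis to oligomers, alkene migration before closure (ring-contracted products) or binding of ruthenium by the two N–H groups may outrun ring closure. The fallback sets out from 21 and returns at 22; it makes the same C4=C5 bond by reductive carbonyl coupling. The two terminal alkenes of 21 are cleaved (OsO4 cat., NMO, acetone–H2O; then NaIO4) to the dialdehyde F6. F6 is added slowly to TiCl3 and Zn–Cu couple in refluxing DME (McMurry macrocyclisation) to give alkene 22, and the route continues with step 14.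

**Further compounds**

F1 | step 8 | lactol, (3S,5S)-5-methyl-3-(pent-4-en-1-yl)oxolan-2-ol, both anomers | C[C@H]1C[C@H](CCCC=C)C(O)O1
F2 | step 8 | pyrrol-2-yl carbinol diol, (2S,4S)-1-[5-(but-3-en-1-yl)-1H-pyrrol-2-yl]-2-(pent-4-en-1-yl)pentane-1,4-diol, both C-1 epimers | C[C@H](O)C[C@H](CCCC=C)C(O)c1ccc(CCC=C)[nH]1
F3 | step 8 | hydroxy diarylmethane, (2S,4S,5S)-5-[5-(but-3-en-1-yl)-1H-pyrrol-2-yl]-5-(3-methoxyfuran-2-yl)-4-(pent-4-en-1-yl)pentan-2-ol | C[C@H](O)C[C@H](CCCC=C)[C@H](c1occc1OC)c1ccc(CCC=C)[nH]1
F4 | step 11 | spiro-epimeric N-Boc lactam, the (5S,7S,9S,10S) isomer of 20 | COC1=CC(=O)N[C@@]12O[C@@H](C)C[C@H](CCCC=C)[C@H]2c2ccc(CCC=C)n2C(=O)OC(C)(C)C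
F5 | step 11 | spiro-epimeric diene, the (5S,7S,9S,10S) isomer of 21 | COC1=CC(=O)N[C@@]12O[C@@H](C)C[C@H](CCCC=C)[C@H]2c2ccc(CCC=C)[nH]2
F6 | step 13 | dialdehyde, 4-[(5R,7S,9S,10S)-4-methoxy-7-methyl-2-oxo-10-[5-(3-oxopropyl)-1H-pyrrol-2-yl]-6-oxa-1-azaspiro[4.5]dec-3-en-9-yl]butanal | COC1=CC(=O)N[C@]12O[C@@H](C)C[C@H](CCCC=O)[C@H]2c2ccc(CCC=O)[nH]2
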